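The cycloheptane (C1 lactone carbinol, C2 acyloxy carbon, C3 quaternary carbinol, C4 methyl-bearing carbon, C5 carbinol, C6, C7 ring fusion) is read as a cyclopentane-1,3-dione (C1, C4, C5, C6, C7) into whose C1–C4 bond the dioxygenated C2–C3 unit is inserted. A De Mayo (2+2) photocycloaddition between the C1=C4 enol double bond of an enantiopure enol lactone (O–C1/C7 γ-lactone tether in place) and the silyl enol ether of dihydroxyacetone acetonide forms C1–C2 and C3–C4 at once; retro-aldol opening of the cyclobutane (C1–C4) gives the seven-membered ring. It exploits the 1,3-relationship of the C1 and C5 oxygens across C4 and the vicinal C2/C3 oxygens.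

Key step: step 6

Remark: ring carbons are called C1–C7 as defined above throughout; β is the face of the cycloheptane that carries the C7 side chain, α the opposite face; the six starting materials are taken as commercial, 28 as the pure trans isomer.

Step 1
Reactants: 1 4-oxohexanoic acid; 2 (S)-4-benzyl-1,3-oxazolidin-2-one
Product: 4 (S)-4-benzyl-3-(4-oxohexanoyl)-1,3-oxazolidin-2-one, via 4-oxohexanoic pivalic anhydride 3 (not isolated)
Conditions: PivCl, Et3N, THF, −20 °C; then 2, LiCl, rt
Reagents that add atoms: none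
Why: Mixed-anhydride N-acylation of the oxazolidinone installs the Evans auxiliary on the carboxyl carbon that becomes C1; no stereocentre is formed.

Step 2
Reactants: 4 (S)-4-benzyl-3-(4-oxohexanoyl)-1,3-oxazolidin-2-one; 5 tert-butyl bromoacetate
Product: 7 tert-butyl (3R)-3-{[(4S)-4-benzyl-2-oxo-1,3-oxazolidin-3-yl]carbonyl}-5-oxoheptanoate, via sodium (Z)-enolate 6 (not isolated)
Conditions: NaN(SiMe3)2 (1.05 equiv), THF, −78 °C; then 5, −78 to −45 °C
Reagents that add atoms: none
Why: Evans asymmetric alkylation, in which the chelated (Z)-enolate is alkylated on the face away from the benzyl group and so sets C7 as (R); one equivalent of base should enolise the far more acidic imide α-CH2 in preference to the ketone.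

Step 3
Reactants: 7 tert-butyl (3R)-3-{[(4S)-4-benzyl-2-oxo-1,3-oxazolidin-3-yl]carbonyl}-5-oxoheptanoate
Product: 8 tert-butyl 2-[(1R)-3-methyl-2,4-dioxocyclopentyl]acetate
Conditions: LiN(SiMe3)2 (2.2 equiv), THF, −78 to 0 °C; 1 M HCl
Reagents that add atoms: none
Why: Intramolecular Claisen (Dieckmann-type) acylation, in which the kinetic enolate of the ethyl ketone CH2 attacks the exocyclic imide carbonyl (5-exo-trig) and expels the auxiliary; the hindered imide α-methine is slow to deprotonate and the product is stored as its dione enolate, so C7 should keep its configuration.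

Step 4
Reactants: 8 tert-butyl 2-[(1R)-3-methyl-2,4-dioxocyclopentyl]acetate
Product: 10 (3aR)-6-methyl-3,3a-dihydro-2H-cyclopenta[b]furan-2,5(4H)-dione (enol lactone), via acid 9 (not isolated)
Conditions: CF3CO2H, CH2Cl2, rt; then EDC·HCl, CH2Cl2, 0 °C to rt
Reagents that add atoms: none
Why: Acidolysis of the tert-butyl ester followed by carbodiimide enol lactonisation onto the neighbouring enol oxygen fixes the enol double bond between C1 and C4, because lactonisation onto the other enol oxygen would need a bridgehead alkene.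

Step 5
Reactants: 11 2,2-dimethyl-1,3-dioxan-5-one
Product: 12 tert-butyl[(2,2-dimethyl-4H-1,3-dioxin-5-yl)oxy]dimethylsilane
Conditions: TBSOTf, Et3N, CH2Cl2, 0 °C
Reagents that add atoms: tert-butyldimethylsilyl trifluoromethanesulfonate CC(C)(C)[Si](C)(C)OS(=O)(=O)C(F)(F)F
Why: Soft enolisation and O-silylation of the symmetric ketone give the silyl enol ether that carries C2, C3, both their oxygens and the C3 carbon substituent.

Step 6
Reactants: 10 (3aR)-6-methyl-3,3a-dihydro-2H-cyclopenta[b]furan-2,5(4H)-dione; 12 tert-butyl[(2,2-dimethyl-4H-1,3-dioxin-5-yl)oxy]dimethylsilane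
Product: 13 cyclobutane photoadduct (C1–C2 and C3–C4 bonds; acetonide ring exo; 3-OTBS endo)
Conditions: hν (350 nm, Pyrex), 12 (4 equiv), MeCN, −20 °C, degassed
Reagents that add atoms: none
Why: Excitation (n→π*) and intersystem crossing give the triplet enone of 10, whose β-carbon C1 adds to the unsubstituted enol ether carbon C2 of 12, and the resulting triplet 1,4-biradical (tertiary α-keto radical at C4, tertiary α-siloxy radical at C3) closes the C3–C4 bond after spin inversion. The closest known reaction is the De Mayo reaction, the enone–alkene (2+2) photocycloaddition of 1,3-dione enol esters with enol ethers. One ring is closed, the cyclobutane C1–C2–C3–C4, by intermolecular radical addition followed by 1,4-biradical recombination, cis-fused to both the cyclopentanone and the dioxane. At C1 and C4 the cyclobutane must form on the cyclopentenone face opposite the lactone CH2, because the γ-lactone can only stay cis-fused, so the C7 stereocentre dictates the absolute sense; C2 and C3 are cis through the ring alkene, and the dioxane ring should lie exo with the small H-2 in the concave position, which places O–C2 and the C3 carbon substituent β and O–C3 α as in the target. The step needs head-to-tail regiochemistry, which the ring oxygen on C2 and the more stabilised biradical should secure, and the exo orientation; an excess of 12 and long-wavelength light should suppress dimerisation of 10.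

Step 7
Reactants: 13 cyclobutane photoadduct
Product: 15 methyl 2-(2β-hydroxy-3β-hydroxymethyl-3α-tert-butyldimethylsilyloxy-4α-methyl-1,5-dioxocyclohept-7β-yl)acetate, via acetonide dione 14 (not isolated)
Conditions: K2CO3, MeOH, 0 °C; then 1 M HCl, THF, rt
Reagents that add atoms: methanol CO
Why: Methoxide opens the lactone and the freed cyclobutanolate undergoes strain-driven retro-aldol cleavage of C1–C4 (De Mayo fragmentation); C4 is set by enolate protonation and equilibration, expected to place the methyl trans to the C3 CH2O group, and dilute acid then hydrolyses the acetonide while the tertiary TBS ether, which blocks the competing C3–C4 retro-aldol, should survive.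

Step 8
Reactants: 15 methyl 2-(2β-hydroxy-3β-hydroxymethyl-3α-tert-butyldimethylsilyloxy-4α-methyl-1,5-dioxocyclohept-7β-yl)acetate
Product: 17 trans-fused γ-lactone keto diol (O–C1 α; 2β-OH; 3β-CH2OH; 3α-OTBS; 4α-CH3; 5-oxo), via hydroxy ester 16 (not isolated)
Conditions: Me4NBH(OAc)3, MeCN–AcOH, −25 °C; then PPTS, CH2Cl2, rt
Reagents that add atoms: none
Why: Saksena–Evans hydroxyl-directed reduction, in which the borate ester of the C2 hydroxyl delivers hydride to the β face of the adjacent C1 ketone only (the C5 ketone has no α- or β-hydroxyl), giving the trans-1,2-diol with C1–OH α, which lactonises with the β side chain to the trans-fused lactone.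

Step 9
Reactants: 17 trans-fused γ-lactone keto diol
Product: 18 trans-fused γ-lactone triol (2β-OH; 3β-CH2OH; 5β-OH; 3α-OTBS; 4α-CH3)
Conditions: (S)-2-methyl-CBS-oxazaborolidine (0.3 equiv), BH3·SMe2 (excess), THF, −20 °C; MeOH
Reagents that add atoms: none
Why: Corey–Bakshi–Shibata reduction, in which the (S)-catalyst distinguishes the branched C4 side from the C6 methylene and delivers hydride to the α face, giving the (R)-carbinol at C5 with OH β and trans to the C4 methyl.

Step 10
Reactants: 18 trans-fused γ-lactone triol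
Product: 19 bis(triethylsilyl) ether (5β-OTES; 3β-CH2OTES; 2β-OH free)
Conditions: Et3SiCl (2.3 equiv), imidazole, DMF, 0 °C
Reagents that add atoms: chlorotriethylsilane CC[Si](Cl)(CC)CC
Why: Site-selective silylation, in which the primary hydroxyl and the less hindered C5 hydroxyl react while the C2 hydroxyl, flanked by the quaternary C3 and by C1, should stay free.

Step 11
Reactants: 19 bis(triethylsilyl) ether
Product: 23 α-methylene lactone 2β-alcohol, via dilithium enolate 20 (not isolated), via Mannich base 21 (not isolated), via ammonium iodide 22 (not isolated)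
Conditions: LiN(iPr)2 (2.5 equiv), THF, −78 °C; CH2=NMe2+ I−, −78 to 0 °C; then MeI, MeOH, rt; then aq. NaHCO3, CH2Cl2
Reagents that add atoms: Eschenmoser's salt (N,N-dimethylmethyleneiminium iodide) C=[N+](C)C.[I-]
Why: Eschenmoser methylenation (lactone enolate Mannich reaction, N-methylation and base-induced elimination of trimethylamine) installs the exocyclic methylene, the C2 alkoxide being a spectator and the new α-stereocentre of 21 being destroyed again.

Step 12
Reactants: 23 α-methylene lactone 2β-alcohol; 24 (R)-2-methylbutanoic acid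
Product: 25 2β-[(2R)-2-methylbutanoyloxy] α-methylene lactone
Conditions: EDC·HCl, DMAP, CH2Cl2, 0 °C to rt
Reagents that add atoms: none
Why: Steglich esterification of the only free hydroxyl; carbodiimide activation at low temperature avoids a ketene and so should keep the α-stereocentre of the acid.

Step 13
Reactants: 25 2β-[(2R)-2-methylbutanoyloxy] α-methylene lactone
Product: 27 3β-carbaldehyde, via alkoxysulfonium chloride 26 (not isolated)
Conditions: (COCl)2, DMSO, CH2Cl2, −78 to −30 °C; then Et3N, −78 °C to rt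
Reagents that add atoms: none
Why: Swern oxidation applied directly to the primary triethylsilyl ether, which is cleaved and oxidised to the aldehyde while the secondary TES and tertiary TBS ethers should persist; the α-quaternary aldehyde cannot epimerise.

Step 14
Reactants: 27 3β-carbaldehyde; 28 (E)-1-bromoprop-1-ene
Product: 30 allylic alcohol (both carbinol epimers), via propenylchromium dichloride 29 (not isolated)
Conditions: CrCl2 (4 equiv), NiCl2 (cat.), DMF, rt
Reagents that add atoms: none
Why: Nozaki–Hiyama–Kishi coupling, in which the alkenylchromium reagent forms with retention of the (E) geometry and adds only to the aldehyde in the presence of ester, lactone and enoate; the carbinol configuration is irrelevant.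

Step 15
Reactants: 30 allylic alcohol
Product: 31 bis-silyl ether of the target (5β-OTES; 3α-OTBS)
Conditions: Dess–Martin periodinane, NaHCO3, CH2Cl2, rt
Reagents that add atoms: none
Why: Dess–Martin oxidation of the allylic alcohol gives the (E)-but-2-enoyl ketone without touching silyl ethers, ester or lactone.

Step 16
Reactants: 31 bis-silyl ether of the target
Product: 32 (3aR,5R,6S,7S,8S,8aR)-7-[(2E)-but-2-enoyl]-5,7-dihydroxy-6-methyl-3-methylidene-2-oxooctahydro-2H-cyclohepta[b]furan-8-yl (2R)-2-methylbutanoate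
Conditions: HF·pyridine, pyridine, THF, 0 °C to rt
Reagents that add atoms: none
Why: Fluoride-mediated global desilylation under buffered acidic conditions removes the secondary TES and tertiary TBS ethers and should tolerate the enone, the α-methylene lactone and the ester.

Compound list
1 | 4-oxohexanoic acid | CCC(=O)CCC(=O)O | starting material
2 | (S)-4-benzyl-1,3-oxazolidin-2-one | O=C1N[C@@H](Cc2ccccc2)CO1 | starting material
3 | 4-oxohexanoic pivalic anhydride | CCC(=O)CCC(=O)OC(=O)C(C)(C)C | intermediate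
4 | (S)-4-benzyl-3-(4-oxohexanoyl)-1,3-oxazolidin-2-one | CCC(=O)CCC(=O)N1[C@@H](Cc2ccccc2)COC1=O | intermediate
5 | tert-butyl bromoacetate | CC(C)(C)OC(=O)CBr | starting material
6 | sodium (Z)-enolate of 4 | CCC(=O)C/C=C(\[O-])N1[C@@H](Cc2ccccc2)COC1=O.[Na+] | intermediate
7 | tert-butyl (3R)-3-{[(4S)-4-benzyl-2-oxo-1,3-oxazolidin-3-yl]carbonyl}-5-oxoheptanoate | CCC(=O)C[C@H](CC(=O)OC(C)(C)C)C(=O)N1[C@@H](Cc2ccccc2)COC1=O | intermediate
8 | tert-butyl 2-[(1R)-3-methyl-2,4-dioxocyclopentyl]acetate (C3 enolisable) | CC1C(=O)C[C@H](CC(=O)OC(C)(C)C)C1=O | intermediate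
9 | 2-[(1R)-3-methyl-2,4-dioxocyclopentyl]acetic acid | CC1C(=O)C[C@H](CC(=O)O)C1=O | intermediate
10 | (3aR)-6-methyl-3,3a-dihydro-2H-cyclopenta[b]furan-2,5(4H)-dione | O=C1C[C@H]2CC(=O)C(C)=C2O1 | intermediate
11 | 2,2-dimethyl-1,3-dioxan-5-one | CC1(C)OCC(=O)CO1 | starting material
12 | tert-butyl[(2,2-dimethyl-4H-1,3-dioxin-5-yl)oxy]dimethylsilane | CC1(C)OCC(O[Si](C)(C)C(C)(C)C)=CO1 | intermediate
13 | cyclobutane photoadduct: lactone O on C1 and CH3 on C4 at the bridgeheads, lactone and cyclobutane on opposite faces of the cyclopentanone, acetonide ring (O–C2, CH2–C3) cis-fused and exo, OTBS on C3 endo | O=C1C[C@H]2CC(=O)[C@@]3(C)[C@]2(O1)[C@@H]4OC(C)(C)OC[C@]34O[Si](C)(C)C(C)(C)C | intermediate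
14 | methyl 2-(7β-cycloheptyl)acetate of the C1/C5-dione with 2β-O/3β-CH2O acetonide, 3α-OTBS, 4α-CH3 | COC(=O)C[C@H]1CC(=O)[C@H](C)[C@@]2(O[Si](C)(C)C(C)(C)C)COC(C)(C)O[C@H]2C1=O | intermediate
15 | methyl 2-(2β-hydroxy-3β-hydroxymethyl-3α-tert-butyldimethylsilyloxy-4α-methyl-1,5-dioxocyclohept-7β-yl)acetate | COC(=O)C[C@H]1CC(=O)[C@H](C)[C@](CO)(O[Si](C)(C)C(C)(C)C)[C@@H](O)C1=O | intermediate
16 | methyl 2-(1α,2β-dihydroxy-3β-hydroxymethyl-3α-tert-butyldimethylsilyloxy-4α-methyl-5-oxocyclohept-7β-yl)acetate | COC(=O)C[C@H]1CC(=O)[C@H](C)[C@](CO)(O[Si](C)(C)C(C)(C)C)[C@@H](O)[C@@H]1O | intermediate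
17 | trans-fused γ-lactone (O–C1 α, C7 side chain β) with 2β-OH, 3β-CH2OH, 3α-OTBS, 4α-CH3, 5-oxo | O=C1C[C@H]2CC(=O)[C@H](C)[C@](CO)(O[Si](C)(C)C(C)(C)C)[C@@H](O)[C@@H]2O1 | intermediate
18 | as 17 with 5β-OH in place of the ketone | O=C1C[C@H]2C[C@@H](O)[C@H](C)[C@](CO)(O[Si](C)(C)C(C)(C)C)[C@@H](O)[C@@H]2O1 | intermediate
19 | as 18 with 5β-OTES and 3β-CH2OTES, 2β-OH free | O=C1C[C@H]2C[C@@H](O[Si](CC)(CC)CC)[C@H](C)[C@](CO[Si](CC)(CC)CC)(O[Si](C)(C)C(C)(C)C)[C@@H](O)[C@@H]2O1 | intermediate
20 | dilithium salt of 19 (C2 alkoxide, lactone enolate) | [Li+].[Li+].[O-]C1=C[C@H]2C[C@@H](O[Si](CC)(CC)CC)[C@H](C)[C@](CO[Si](CC)(CC)CC)(O[Si](C)(C)C(C)(C)C)[C@@H]([O-])[C@@H]2O1 | intermediate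
21 | α-(dimethylaminomethyl) lactone (Mannich base, α-carbon configuration left open, removed in the elimination) | CN(C)CC1C(=O)O[C@@H]2[C@@H]1C[C@@H](O[Si](CC)(CC)CC)[C@H](C)[C@@](O[Si](C)(C)C(C)(C)C)(CO[Si](CC)(CC)CC)[C@H]2O | intermediate
22 | α-(trimethylammoniomethyl) lactone iodide | C[N+](C)(C)CC1C(=O)O[C@@H]2[C@@H]1C[C@@H](O[Si](CC)(CC)CC)[C@H](C)[C@@](O[Si](C)(C)C(C)(C)C)(CO[Si](CC)(CC)CC)[C@H]2O.[I-] | intermediate
23 | α-methylene lactone with 2β-OH, 5β-OTES, 3β-CH2OTES, 3α-OTBS | C=C1C(=O)O[C@@H]2[C@@H]1C[C@@H](O[Si](CC)(CC)CC)[C@H](C)[C@@](O[Si](C)(C)C(C)(C)C)(CO[Si](CC)(CC)CC)[C@H]2O | intermediate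
24 | (R)-2-methylbutanoic acid | CC[C@@H](C)C(=O)O | starting material
25 | 2β-(2R)-2-methylbutanoate of 23 | C=C1C(=O)O[C@@H]2[C@@H]1C[C@@H](O[Si](CC)(CC)CC)[C@H](C)[C@@](O[Si](C)(C)C(C)(C)C)(CO[Si](CC)(CC)CC)[C@H]2OC(=O)[C@H](C)CC | intermediate
26 | alkoxy(dimethyl)sulfonium chloride at the C3 CH2O group | C=C1C(=O)O[C@@H]2[C@@H]1C[C@@H](O[Si](CC)(CC)CC)[C@H](C)[C@@](O[Si](C)(C)C(C)(C)C)(CO[S+](C)C)[C@H]2OC(=O)[C@H](C)CC.[Cl-] | intermediate
27 | 3β-carbaldehyde (5β-OTES, 3α-OTBS, 2β-ester) | C=C1C(=O)O[C@@H]2[C@@H]1C[C@@H](O[Si](CC)(CC)CC)[C@H](C)[C@@](O[Si](C)(C)C(C)(C)C)(C=O)[C@H]2OC(=O)[C@H](C)CC | intermediate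
28 | (E)-1-bromoprop-1-ene | C/C=C/Br | starting material
29 | (E)-prop-1-enylchromium dichloride | C/C=C/[Cr](Cl)Cl | intermediate
30 | 3β-[(E)-1-hydroxybut-2-enyl] compound (carbinol epimers) | C=C1C(=O)O[C@@H]2[C@@H]1C[C@@H](O[Si](CC)(CC)CC)[C@H](C)[C@@](O[Si](C)(C)C(C)(C)C)(C(O)/C=C/C)[C@H]2OC(=O)[C@H](C)CC | intermediate
31 | 5-O-triethylsilyl 3-O-tert-butyldimethylsilyl ether of the target | C=C1C(=O)O[C@@H]2[C@@H]1C[C@@H](O[Si](CC)(CC)CC)[C@H](C)[C@@](O[Si](C)(C)C(C)(C)C)(C(=O)/C=C/C)[C@H]2OC(=O)[C@H](C)CC | intermediate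
32 | (3aR,5R,6S,7S,8S,8aR)-7-[(2E)-but-2-enoyl]-5,7-dihydroxy-6-methyl-3-methylidene-2-oxooctahydro-2H-cyclohepta[b]furan-8-yl (2R)-2-methylbutanoate | C=C1C(=O)O[C@@H]2[C@@H]1C[C@@H](O)[C@H](C)[C@@](O)(C(=O)/C=C/C)[C@H]2OC(=O)[C@H](C)CC | target

Total step count: 16. Longest linear sequence: 15 steps (steps 1–4 and 6–16); step 5 is a one-step side branch.

Steps most likely to fail

Step 6. The crowded 1,4-biradical may fragment back to the partners faster than it closes, or the dioxane ring may enter endo because the bulky silyloxy group has to sit in the concave position. The fallback uses a smaller silyl group in the cycloaddition and exchanges it before any base is met. It sets out from 11 and 10 and comes back at 13. Ketone 11 is converted (Me3SiCl, Et3N, NaI, MeCN) into [(2,2-dimethyl-4H-1,3-dioxin-5-yl)oxy]trimethylsilane F1, which is irradiated with 10 as in step 6 to the trimethylsilyl photoadduct F2. Buffered HF·pyridine frees the tertiary cyclobutanol F3, and TBSOTf with 2,6-lutidine at −78 °C gives 13.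

Step 7. While the 1,4-dione sits in basic methanol, epimerisation at C7 or C2 (both α to the new C1 ketone) or β-elimination of the C3 silyloxy group may compete. The fallback opens the lactone with the much less basic hydroperoxide anion and carries the side chain as the acid. It sets out from 13 and comes back at 17. LiOH and H2O2 in THF–H2O at 0 °C give, after retro-aldol and acidification, the acetonide keto acid F4. 1 M HCl in THF removes the acetonide to give the diol keto acid F5. The directed reduction of step 8 then gives the hydroxy acid F6, which lactonises under PPTS to 17.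

Step 10. Silylation of the C2 hydroxyl may compete with that of the C5 hydroxyl, so that site selectivity is lost. The fallback masks the C2 hydroxyl and the CH2OH group together before the C5 hydroxyl is silylated. It sets out from 18 and comes back at 19. PhB(OH)2 in toluene over molecular sieves gives the cyclic phenylboronate F7 of the 1,3-diol. Et3SiCl and imidazole silylate the remaining C5 hydroxyl to give the boronate silyl ether F8. Exchange of the boronate onto pinacol frees the C5-O-triethylsilyl diol F9, whose primary hydroxyl alone is silylated (Et3SiCl 1.05 equiv, imidazole, −20 °C) to give 19.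

Further compounds
F1 | step 6 | [(2,2-dimethyl-4H-1,3-dioxin-5-yl)oxy]trimethylsilane | CC1(C)OCC(O[Si](C)(C)C)=CO1
F2 | step 6 | trimethylsilyl analogue of photoadduct 13 | O=C1C[C@H]2CC(=O)[C@@]3(C)[C@]2(O1)[C@@H]4OC(C)(C)OC[C@]34O[Si](C)(C)C
F3 | step 6 | tertiary cyclobutanol (desilylated photoadduct) | O=C1C[C@H]2CC(=O)[C@@]3(C)[C@]2(O1)[C@@H]4OC(C)(C)OC[C@]34O
F4 | step 7 | acetonide keto acid (carboxylic acid analogue of 14) | OC(=O)C[C@H]1CC(=O)[C@H](C)[C@@]2(O[Si](C)(C)C(C)(C)C)COC(C)(C)O[C@H]2C1=O
F5 | step 7 | diol keto acid (carboxylic acid analogue of 15) | OC(=O)C[C@H]1CC(=O)[C@H](C)[C@](CO)(O[Si](C)(C)C(C)(C)C)[C@@H](O)C1=O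
F6 | step 7 | hydroxy acid (carboxylic acid analogue of 16) | OC(=O)C[C@H]1CC(=O)[C@H](C)[C@](CO)(O[Si](C)(C)C(C)(C)C)[C@@H](O)[C@@H]1O
F7 | step 10 | cyclic phenylboronate of 18 (across O–C2 and CH2O–C3) | O=C1C[C@H]2C[C@@H](O)[C@H](C)[C@@]3(O[Si](C)(C)C(C)(C)C)COB(c4ccccc4)O[C@H]3[C@@H]2O1
F8 | step 10 | 5-O-triethylsilyl ether of F7 | O=C1C[C@H]2C[C@@H](O[Si](CC)(CC)CC)[C@H](C)[C@@]3(O[Si](C)(C)C(C)(C)C)COB(c4ccccc4)O[C@H]3[C@@H]2O1
F9 | step 10 | 5-O-triethylsilyl diol (2β-OH and CH2OH free) | O=C1C[C@H]2C[C@@H](O[Si](CC)(CC)CC)[C@H](C)[C@](CO)(O[Si](C)(C)C(C)(C)C)[C@@H](O)[C@@H]2O1
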